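Take the whole electrophile charge as unit, and measure the free base in it too: 0.400 in the spring run, 0.600 in the summer run, 0.800 in the new flask.

| flask | electrophile | free base | protonated nucleophile | remark | time |
|---|---|---|---|---|---|
| spring | 1.5 M (fed, over 2.5 h) | 0.60 M | 2.25 M | run made earlier |  |
| summer | 1.5 M (fed, over 2.5 h) | 0.90 M | 2.25 M | run made earlier |  |
| flask | 1.5 M (fed, over 2.5 h) | 1.20 M | 2.25 M |  | 2.5 h |

- spring (time / min: electrophile / %, target / %): 15.0: 9.4, 0; 40.0: 24.7, 1.8; 80.0: 48.0, 5.5; 120: 71.4, 8.9
- summer (time / min: electrophile / %, target / %): 10.0: 6.4, 0; 20.0: 12.2, 1.1; 50.0: 28.9, 4.2; 120: 66.7, 13.1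

(each reading ± 0.5 percentage points)

- what was read earlier has a scatter of 0.5 percentage points, one standard deviation
- percentages count the whole charge, also what has not yet gone in

- amount of electrophile in percent of the electrophile charged, at 30 min, 80 min and 2.5 h

Start with the bound from above. The feed is steady, so the electrophile in the new flask can't exceed the fed fraction, 20.0% at 30 min, 53.3% at 80 min and 100% at 2.5 h. In the spring run, electrophile and target add up to 80.3% at 120 min against 80.0% fed, and most of it is still electrophile: this is accumulation.

Now tighten the bound. At 120 min the spring run reads 0.223 and the summer run 0.218: call this target fraction divided by base fraction the yield per base. Take it as a function of time, and multiply it by 0.800 for the new flask.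

For the first time asked, the summer reading at 20.0 min and the spring reading at 40.0 min put the estimate of the electrophile between 16.4% and 18.5%. For the second, the spring reading at the same time gives an estimate of 42.3%, give or take 1 percentage point. For the end of the feed, hold the yield per base at its last spring reading to get the upper estimate, 82.2%. Then continue at the last spring pace, 0.128 h⁻¹ in yield per base, to get the lower estimate, 77.1%.

The forecast gives 17.4%, 43% and 78.5%, inside these brackets, on the ground that “the conjugate acid formed suppresses free nucleophile”.

The new flask gives 17.5%, 42.9% and 78.7%, each inside its bracket.

    nucleophile + acid set free ⇌ protonated nucleophile, settled at all times (K = 5600 L mol⁻¹)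
    nucleophile ⇌ dormant form (K = 1.50, k = 1.10 h⁻¹)
    electrophile + nucleophile → acid set free + target (k = 0.730 L mol⁻¹ h⁻¹)
    acid set free + free base ⇌ salt of the base, settled at all times (K = 25000 L mol⁻¹)

At 2.50 h the new flask holds 2.2% of its free base unbound, less than the 79% of its electrophile. Its target then stands at 21.3%, a yield per base of 0.266. At 5.00 h the target in this flask stands at 32.8%, a yield per base of 0.410.

The runs are calculated from invented constants; noise was put on by code.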